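The starting complex was slow to go: in theta 16.2% of it still stood at 6.00 h. You asked me for a quick number on birch, with the hunch that it would end with starting complex left over.

| setting | theta | epsilon | birch | alder |
|---|---|---|---|---|
| starting complex | 0.068 M (fed, over 2.5 h) | 0.068 M (fed, over 2.5 h) | 0.068 M (fed, over 2.5 h) | 0.068 M (fed, over 2.5 h) |
| incoming ligand | 0.20 M | 0.24 M | 0.136 M | 0.170 M |
| remark | run made earlier | run made earlier |  |  |
| time |  |  | 12 h | 12 h |

| run | time / h | complex with three exchanged / % | starting complex / % |
|---|---|---|---|
| theta | 1.00 | 3.5 | 24.6 |
| theta | 2.00 | 8.2 | 38.1 |
| theta | 3.00 | 15.0 | 35.9 |
| theta | 6.00 | 16.2 | 16.2 |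
| theta | 12.0 | 17.9 | 10.7 |
| epsilon | 1.00 | 4.4 | 22.2 |
| epsilon | 3.00 | 17.1 | 29.4 |
| epsilon | 6.00 | 15.8 | 11.3 |
| epsilon | 8.00 | 15.0 | 5.6 |
| epsilon | 12.0 | 16.8 | 2.6 |

(readings scatter by 1 percentage point)

- for complex with three exchanged the crystals are counted in
- as a solid, counted per litre of solution: crystals
- what was read earlier has a scatter of 1 percentage point, one standard deviation
- candidate steps: starting complex + incoming ligand <-> leaving ligand + complex with one exchanged; complex with one exchanged + incoming ligand <-> leaving ligand + complex with two exchanged; complex with three exchanged <-> isomer of the product; complex with two exchanged + incoming ligand <-> leaving ligand + complex with three exchanged; crystals <-> complex with three exchanged; leaving ligand -> by-product carried off; complex with three exchanged + incoming ligand <-> leaving ligand + complex with four exchanged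
- percentages count the whole charge, also what has not yet gone in

- which of these holds the largest part of the starting complex at the end of birch (complex with two exchanged / complex with one exchanged / starting complex / complex with three exchanged / complex with four exchanged)
- which of these holds the largest part of the starting complex at the end of alder (complex with two exchanged / complex with one exchanged / starting complex / complex with three exchanged / complex with four exchanged)
- how much complex with three exchanged is there at the end of birch, in percent of the starting complex charged

I worked with the fraction left, not the fraction made. I took incoming ligand as the limiting reagent, assumed that both earlier runs had taken up their whole charge of it by the last reading, and divided the equivalents charged by the share of starting complex reacted: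

theta: 2.94 / 89.3% = 3.29

epsilon: 3.53 / 97.4% = 3.62

This ratio is the ligand price, the ligands taken up per starting complex reacted. As a reading it was lower in theta than in epsilon, so it rose by 0.561 per equivalent. I carried that straight line down, an extrapolation from two runs:

birch: 2.00 equivalents, price 2.77, fraction left 0.278

alder: 2.50 equivalents, price 3.05, fraction left 0.180

The price doesn't say how the reacted part shares out, so on the other questions I stood with the forecast. For birch it reckoned that “ligand runs out with about 30% starting complex left”, and it named starting complex for birch, complex with four exchanged for alder and 13% for the amount asked. My fraction left for birch stood a little below its figure.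

Birch gave 14.2% of complex with three exchanged, and its largest holder was starting complex, at 27.9%; alder's was complex with four exchanged.

    starting complex + incoming ligand ⇌ leaving ligand + complex with one exchanged (K = 0.251, k = 0.0990 L mol⁻¹ min⁻¹)
    complex with one exchanged + incoming ligand ⇌ leaving ligand + complex with two exchanged (K = 2.10, k = 0.298 L mol⁻¹ min⁻¹)
    complex with three exchanged ⇌ isomer of the product (K = 1.33, k = 0.0137 min⁻¹)
    complex with two exchanged + incoming ligand ⇌ leaving ligand + complex with three exchanged (K = 13.4, k = 0.272 L mol⁻¹ min⁻¹)
    crystals ⇌ complex with three exchanged, rate k5*(cs5 - [complex with three exchanged]) while solid is left; crystals form when [complex with three exchanged] > cs5 (solubility = 49.0 mM, k = 0.280 min⁻¹)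
    leaving ligand → by-product carried off (k = 0.0695 min⁻¹)
    complex with three exchanged + incoming ligand ⇌ leaving ligand + complex with four exchanged (K = 0.655, k = 0.123 L mol⁻¹ min⁻¹)

Incoming ligand stood at 0.759% of its charge in birch at 12.0 h, and with that remainder taken off, the price read back from birch was 2.75. The same line, carried to 0.794 equivalents in a neighbour of birch charged with 0.054 M of incoming ligand, gave a price of 2.09 and a fraction left of 0.620; that flask ended with 58.7% starting complex.

The numbers in the tables were generated by integration with made-up constants; the scatter is artificial.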